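# Design of a total synthesis of the target (24)

## The problem

The target (24) is a cardamonin-type chalcone. Its ring A (the 2,4-dihydroxy-6-methoxy acyl arene) is bonded, through the carbon between the two hydroxyls, to C7 of a 1,7-diarylhept-5-en-3-ol. The chain is numbered from the CH2 on ring B: C7 is a methine carrying ring A, ring C (4-hydroxyphenyl) and the C5=C6 (E) double bond, and C3 carries the secondary alcohol.

Ring A has five different substituents on six carbons. The order OMe / H / OH / C7 / OH / acyl has to be fixed without relying on selective O-methylation or C-acylation of a phloroglucinol.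

The two stereocentres, C3 (R) and C7 (R), are separated by a methylene and the trans alkene. Neither can direct the other, so each needs its own reagent control. Joining the halves after both are set avoids any matched/mismatched issue.

C7 is doubly benzylic and allylic. Strong base can epimerise it or move the C5=C6 bond into conjugation. Strong acid can ionise the C7–ring A bond of the electron-rich arene towards a para-quinone-methide-type cation. The chalcone enone is a Michael acceptor that can close onto the ortho hydroxyl to a flavanone, the four phenols are oxidation-prone, and both (E)-alkenes must survive.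

The enabling feature is that the six carbons of ring A divide into a four-carbon and a two-carbon open-chain piece. C(OH)–C(C7)–C(OH)–CH is a 2-substituted acetoacetate in the form of its bis(silyl enol ether). C(OMe)–C(acyl) is 4-methoxybut-3-yn-2-one. One cycloaddition–aromatisation therefore places all five substituents at once.

## Retrosynthesis

**24 ⇒ 21 + 22.** The enone C=C of the chalcone is cut back to acetophenone 21 and benzaldehyde 22. Carrying a cinnamoyl group through ring formation would put a second Michael acceptor into the cycloaddition. Acylating a finished arene would expose C7 to Lewis acid. The precursor is nine carbons smaller and has no enone. The forward aldol condensation must tolerate free ring A hydroxyls. Its hydroxide also removes the two aryl silyl ethers (through tetraphenol 23), so no separate deprotection step is needed.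

**21 ⇒ 18 + 16.** Two ring A bonds are cut: CH–C(OMe) and C(OH)–C(acetyl). The neighbouring cuts are weaker. C7–ring A (Friedel–Crafts) gives no control of C7 and needs acid. Ring A–acyl or O–Me cuts need differentiation of near-equivalent oxygens. The cut chosen turns a pentasubstituted benzene into acyclic diene 18 and the four-carbon ynone 16, with every substituent placed by polarity. The forward reaction has to be thermal and free of Lewis acid. The CH2 terminus of 18 must add to the methoxy-bearing alkyne carbon and the ketene acetal carbon must close onto the acyl-bearing carbon (cycloadduct 19). Loss of the silyl methyl ether (arene 20) and mild hydrolysis then give 21.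

**18 ⇒ 17 ⇒ 12.** Only O–Si bonds are removed. Diene 18 comes from β-silyloxy enoate 17 by γ-deprotonation and O-silylation, and 17 from keto ester 12 by soft enolisation. The free C3 hydroxyl of 12 is silylated in the same operation and released again in the work-up of the ring-forming step, which saves a protection/deprotection pair. The second enolisation must take a methyl proton and leave the C7 methine alone.

**16 ⇒ 13 + 14.** The alkyne–carbonyl bond is cut. Chloroacetal 13 gives lithium methoxyacetylide 15 by elimination, and N-methoxy-N-methylacetamide 14 acylates it without over-addition. Both are simple commercial liquids.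

**12 ⇒ 11 + 5.** The C5=C6 double bond is cut by cross-metathesis into allylated keto ester 11 and homoallylic alcohol 5. The neighbouring option, conjugate addition of a C1–C6 alkenylboron reagent to an arylidene acetoacetate, would set C7 and the alkene together. It costs an alkyne, a hydroboration and an acceptor of mixed geometry, and is kept as the fallback. The cut gives two fragments of similar size, each with one stereocentre. The forward reaction must be E-selective and must not migrate the terminal alkene of 11.

**11 ⇒ 9 + 10.** The bond from C7 to the acetoacetate α-carbon is cut. Branched-selective, iridium-catalysed allylic alkylation of cinnamyl carbonate 9 with methyl acetoacetate 10 sets C7. The α-carbon epimers do not matter because that carbon becomes sp2.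

**9 ⇒ 8 ⇒ 7 ⇒ 6.** Carbonate 9 comes from allylic alcohol 8, this from silylated cinnamate 7, and this from methyl (E)-4-hydroxycinnamate 6 by functional-group operations only.

**5 ⇒ 3 ⇒ 2 ⇒ 1.** The C3–C4 bond is cut by reagent-controlled allylboration of aldehyde 3 (through borinate 4), which sets C3. Aldehyde 3 comes from ester 2 and this from methyl 3-(4-hydroxyphenyl)propanoate 1.

## Roads not taken

**Alternative 1: ring A from a 4-methoxy-2-pyrone.** The cut is the ring bond between the C7-bearing carbon and a neighbouring C–OH. In the forward step an alkoxide opens the lactone of pyrone A1 (4-methoxy-2-pyrone with a CH2–C7 side chain at position 6). The liberated ketone enolises at that CH2, which attacks the new ester to give the 2-substituted 5-methoxyresorcinol A2.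
- Merits: the carbocyclisation is well known, the methoxy group is fixed from the start, and A2 is symmetric, so later C-acylation has only one possible site.
- Weak points: the acyl group is still missing. It would have to be installed by electrophilic substitution on an arene carrying the acid-sensitive, doubly benzylic C7, followed by the same aldol condensation. C7 would also have to be set β to a pyrone, for which no direct asymmetric method is obvious.
- Comparison: the ring closure is better precedented than the cycloaddition leading to 21. The chosen plan sets against this that 21 already carries the acetyl group, that no Friedel–Crafts chemistry touches the finished arene, and that the route is at least two steps shorter.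

**Alternative 2: Danheiser benzannulation.** Three ring bonds are made in one thermal cascade. Cyclobutenone A3 (3-silyloxy, C7 unit on the sp3 carbon) opens to a vinylketene, adds methoxyacetylene A4, reopens and closes by 6π electrocyclisation to the mono-silylated resorcinol A5.
- Merits: neutral conditions and cascade-defined regiochemistry.
- Weak points: A3 is a long synthesis in its own right. A4 is volatile and must be made. The cascade needs prolonged heating of a substrate with a doubly allylic C7–H. Again the acyl group has to be added afterwards.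
- Comparison: in predictability of the ring-forming step it is comparable to the chosen plan. The chosen plan needs only an acetoacetate and a four-carbon ynone and reaches 21 with the acyl group in place.

**Alternative 3: biomimetic Claisen folding.** The cut is the ring bond between the acetyl-bearing carbon and the adjacent C–OH. An alkoxide opens the 4-hydroxy-2-pyrone A6 (a lactone-masked triketo ester). The CH2 between the two ketones attacks the ester to give the 3-substituted 2,4,6-trihydroxyacetophenone A7.
- Merits: cheap reagents, firm precedent in polyketide chemistry, and a C7 substituent that blocks the competing aldol aromatisation. A6 would also derive from the same keto ester 12.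
- Weak point: A7 has three hydroxyls. The target needs only the one between CH and acyl methylated, whereas methylation of phloroacetophenones favours the para hydroxyl. A protect–methylate–deprotect sequence would be needed, with a doubtful distinction between the two chelated ortho hydroxyls.
- Comparison: the key step of this road is probably more reliable than step 12. The chosen plan offsets that by building the methoxy group in, so that no oxygen differentiation is needed at all.

Key step: step 12

## Remarks before the steps

- Assumption on catalyst sense: the (+)-α-pinene-derived allylborane and the (Ra,Rc,Rc)-phosphoramidite–iridium catalyst are taken to induce as they do with unbranched alkanals and with cinnamyl carbonate/malonate; the mirror-image reagents are equally available if the sense proves opposite.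
- Compounds 11, 12, 17, 18 and 19 are carried as mixtures at centres or double bonds that vanish in step 12 (α-carbon of the keto ester, enol ether geometry, ketal carbon); these are left undefined in the SMILES.
- Ynone 16 and diene 18 are moisture-sensitive and are used freshly prepared, without chromatography.

## Route

Step 1
Reactants: 1 methyl 3-(4-hydroxyphenyl)propanoate
Product: 2 methyl 3-[4-(tert-butyldimethylsilyloxy)phenyl]propanoate
Conditions: TBSCl, imidazole, DMF, rt
Reagents that add atoms: tert-butyldimethylsilyl chloride (TBSCl), CC(C)(C)[Si](C)(C)Cl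
Why: Standard phenol silylation; the aryl silyl ether should survive hydride, boron, metathesis and enol silylation chemistry and is removed by hydroxide in step 13.

Step 2
Reactants: 2 methyl 3-[4-(tert-butyldimethylsilyloxy)phenyl]propanoate
Product: 3 3-[4-(tert-butyldimethylsilyloxy)phenyl]propanal
Conditions: iBu2AlH (1.1 equiv), CH2Cl2, −78 °C; aq. KNaC4H4O6 work-up
Reagents that add atoms: none
Why: Partial ester reduction; at −78 °C the tetrahedral aluminium hemiacetal persists and releases the aldehyde only on work-up.

Step 3
Reactants: 3 3-[4-(tert-butyldimethylsilyloxy)phenyl]propanal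
Product: 5 (R)-1-[4-(tert-butyldimethylsilyloxy)phenyl]hex-5-en-3-ol, via diisopinocampheylborinate 4 (not isolated)
Conditions: (−)-Ipc2BOMe, allylMgBr, Et2O, 0 °C → rt; then 3, −78 °C; then 30% H2O2, pH 7 NaH2PO4/Na2HPO4 buffer, MeOH, 0 °C → rt
Reagents that add atoms: allylmagnesium bromide, C=CC[Mg]Br
Why: Brown allylation through a chair six-membered transition state; the allylborane from (+)-α-pinene should deliver allyl to the Si face of an unbranched alkanal, setting C3 as (R), and buffered peroxide cleaves borinate 4 without touching the aryl silyl ether.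

Step 4
Reactants: 6 methyl (E)-3-(4-hydroxyphenyl)prop-2-enoate
Product: 7 methyl (E)-3-[4-(tert-butyldimethylsilyloxy)phenyl]prop-2-enoate
Conditions: TBSCl, imidazole, DMF, rt
Reagents that add atoms: tert-butyldimethylsilyl chloride (TBSCl), CC(C)(C)[Si](C)(C)Cl
Why: Phenol silylation as in step 1; a free phenol would compete as an O-nucleophile in step 7.

Step 5
Reactants: 7 methyl (E)-3-[4-(tert-butyldimethylsilyloxy)phenyl]prop-2-enoate
Product: 8 (E)-3-[4-(tert-butyldimethylsilyloxy)phenyl]prop-2-en-1-ol
Conditions: iBu2AlH (2.5 equiv), CH2Cl2, −78 → 0 °C; aq. KNaC4H4O6 work-up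
Reagents that add atoms: none
Why: 1,2-Reduction of an α,β-unsaturated ester to the allylic alcohol with excess iBu2AlH; conjugate reduction is not expected and the alkene geometry is kept.

Step 6
Reactants: 8 (E)-3-[4-(tert-butyldimethylsilyloxy)phenyl]prop-2-en-1-ol
Product: 9 (E)-3-[4-(tert-butyldimethylsilyloxy)phenyl]prop-2-en-1-yl methyl carbonate
Conditions: ClCO2Me, pyridine, CH2Cl2, 0 °C
Reagents that add atoms: methyl chloroformate, COC(=O)Cl
Why: O-Acylation gives the linear methyl carbonate, which serves in step 7 as leaving group and as internal source of methoxide base.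

Step 7
Reactants: 9 (E)-3-[4-(tert-butyldimethylsilyloxy)phenyl]prop-2-en-1-yl methyl carbonate; 10 methyl acetoacetate
Product: 11 methyl 2-[(1S)-1-[4-(tert-butyldimethylsilyloxy)phenyl]prop-2-en-1-yl]-3-oxobutanoate (α-carbon epimers)
Conditions: [Ir(cod)Cl]2 (2 mol%), (Ra)-BINOL-derived N,N-bis[(R)-1-phenylethyl]phosphoramidite (4 mol%), TBD (8 mol%), THF, rt; 10 (2 equiv)
Reagents that add atoms: none
Why: Iridium-catalysed asymmetric allylic alkylation: the cyclometalated iridium–phosphoramidite complex ionises the carbonate, released methoxide deprotonates 10, and the stabilised enolate attacks the aryl-bearing allyl terminus (branched selectivity). The (Ra,Rc,Rc) ligand should set C7 as (S) in 11, the arrangement that becomes 7R once ring A replaces the α-carbon; excess 10 suppresses double allylation.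

Step 8
Reactants: 11 methyl 2-[(1S)-1-[4-(tert-butyldimethylsilyloxy)phenyl]prop-2-en-1-yl]-3-oxobutanoate; 5 (R)-1-[4-(tert-butyldimethylsilyloxy)phenyl]hex-5-en-3-ol
Product: 12 methyl 2-[(1S,2E,5R)-1,7-bis[4-(tert-butyldimethylsilyloxy)phenyl]-5-hydroxyhept-2-en-1-yl]-3-oxobutanoate (α-carbon epimers)
Conditions: second-generation Hoveyda–Grubbs catalyst RuCl2(H2IMes)(=CH-C6H4-2-OiPr) (5 mol%), 5 (2.5 equiv), 1,4-benzoquinone (10 mol%), CH2Cl2, 40 °C
Reagents that add atoms: none
Why: Olefin cross-metathesis between an allylically branched terminal alkene that homodimerises slowly and an excess of a fast-reacting homoallylic alcohol; the bulky allylic centre should enforce the E geometry under thermodynamic control, and benzoquinone suppresses ruthenium hydride-mediated migration of the alkene of 11. Neither stereocentre is touched.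

Step 9
Reactants: 13 chloroacetaldehyde dimethyl acetal; 14 N-methoxy-N-methylacetamide
Product: 16 4-methoxybut-3-yn-2-one, via lithium methoxyacetylide 15 (not isolated)
Conditions: LiNEt2 (3.1 equiv), THF, 0 °C; then 14, −78 °C; AcOH, −78 °C; cold water/pentane
Reagents that add atoms: none
Why: Twofold elimination and deprotonation of the chloroacetal by the lithium amide give acetylide 15, whose acylation by the N-methoxy-N-methylamide stops at the chelated tetrahedral adduct. Acid quench at −78 °C protonates the amines before the ynone is released, which should prevent their conjugate addition.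

Step 10
Reactants: 12 methyl 2-[(1S,2E,5R)-1,7-bis[4-(tert-butyldimethylsilyloxy)phenyl]-5-hydroxyhept-2-en-1-yl]-3-oxobutanoate
Product: 17 methyl 2-[(1R,2E,5R)-1,7-bis[4-(tert-butyldimethylsilyloxy)phenyl]-5-(trimethylsilyloxy)hept-2-en-1-yl]-3-(trimethylsilyloxy)but-2-enoate (enol ether E/Z mixture)
Conditions: Me3SiOTf (2.4 equiv), Et3N (3 equiv), Et2O, 0 °C → rt; pentane extraction under Ar
Reagents that add atoms: trimethylsilyl trifluoromethanesulfonate, C[Si](C)(C)OS(=O)(=O)C(F)(F)F
Why: Soft enolisation of the β-keto ester with silyl triflate and amine gives the silyl enol ether, and the C3 alcohol is silylated in the same operation. Any regioisomeric enol ether converges on 18 in step 11; the C7 descriptor changes only through ligand priority.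

Step 11
Reactants: 17 methyl 2-[(1R,2E,5R)-1,7-bis[4-(tert-butyldimethylsilyloxy)phenyl]-5-(trimethylsilyloxy)hept-2-en-1-yl]-3-(trimethylsilyloxy)but-2-enoate
Product: 18 (3R,4E,7R)-3,9-bis[4-(tert-butyldimethylsilyloxy)phenyl]-1-methoxy-2-[1-(trimethylsilyloxy)ethenyl]-1,7-bis(trimethylsilyloxy)nona-1,4-diene (the 2-substituted 1-methoxy-1,3-bis(trimethylsilyloxy)buta-1,3-diene)
Conditions: LiN(iPr)2 (1.3 equiv), THF, −78 °C; Me3SiCl, −78 °C → rt; pentane, filtration under Ar; used crude
Reagents that add atoms: trimethylsilyl chloride, C[Si](C)(C)Cl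
Why: Kinetic γ-deprotonation of the β-silyloxy enoate and O-silylation of the lithium dienolate is the standard two-stage preparation of 1-alkoxy-1,3-bis(silyloxy)dienes. The exposed methyl protons should react faster than the hindered C7 methine, so C7 is expected to stay intact.

Step 12
Reactants: 18 the 2-substituted 1-methoxy-1,3-bis(trimethylsilyloxy)buta-1,3-diene; 16 4-methoxybut-3-yn-2-one
Product: 21 1-[3-[(1R,2E,5R)-1,7-bis[4-(tert-butyldimethylsilyloxy)phenyl]-5-hydroxyhept-2-en-1-yl]-2,4-dihydroxy-6-methoxyphenyl]ethan-1-one, via cyclohexadiene cycloadduct 19 (not isolated), via silylated arene 20 (not isolated)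
Conditions: 16 (2.5 equiv), toluene, −78 °C → rt, then 60 °C; then 1 M aq. HCl, THF, 0 °C
Reagents that add atoms: none
Why: A polarised, asynchronous [4+2] cycloaddition of an electron-rich 1-alkoxy-1,3-bis(silyloxy)diene with an acetylenic ketone, the known route from such dienes to resorcinols. The unsubstituted CH2 terminus of 18, its most nucleophilic carbon, bonds first to the methoxy-bearing alkyne carbon of 16 (the β-carbon of the ynone), giving an allenolate and a silyloxy-stabilised allyl cation delocalised onto the ketene acetal carbon. The allenolate carbon then closes onto that carbon (in the stepwise limit a 6-exo-trig Claisen-type closure; the four-membered alternative is strained and reversible) to give cyclohexadiene 19. Loss of MeOSiMe3 from the ketal carbon and tautomerisation of the dienone give arene 20, and dilute acid removes both trimethylsilyl ethers while the aryl tert-butyldimethylsilyl ethers stay. No stereocentre is created: the ketal carbon of 19 and the enol ether geometries vanish on aromatisation, and C7 and C3 are spectators. The one selectivity needed is regiochemical; it is secured by matched polarity (diene CH2 to ynone β-carbon) and by the C7 substituent on the central diene carbon, which makes closure through that carbon unable to aromatise. Lewis acids are left out because they would favour carbonyl addition, and the methyl ynol ether cannot fragment by a retro-ene path, so moderate heating should be tolerated.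

Step 13
Reactants: 21 1-[3-[(1R,2E,5R)-1,7-bis[4-(tert-butyldimethylsilyloxy)phenyl]-5-hydroxyhept-2-en-1-yl]-2,4-dihydroxy-6-methoxyphenyl]ethan-1-one; 22 benzaldehyde
Product: 24 target, via desilylated acetophenone 23 (not isolated)
Conditions: 22 (3 equiv), KOH (50% aq., excess), EtOH, rt, under Ar; then 1 M aq. HCl to pH 5, 0 °C
Reagents that add atoms: none
Why: Claisen–Schmidt condensation: hydroxide first cleaves the two aryl silyl ethers at silicon (phenoxide leaving groups) to give 23, then the acetyl enolate adds to benzaldehyde and the aldol dehydrates by E1cB to the thermodynamically preferred (E)-enone. The 6-methoxy group and the phenoxide form disfavour flavanone closure, and hydroxide at rt is not expected to reach the C7–H.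

## Compound list

1 | methyl 3-(4-hydroxyphenyl)propanoate | COC(=O)CCc1ccc(O)cc1 | starting material
2 | methyl 3-[4-(tert-butyldimethylsilyloxy)phenyl]propanoate | COC(=O)CCc1ccc(O[Si](C)(C)C(C)(C)C)cc1 | intermediate
3 | 3-[4-(tert-butyldimethylsilyloxy)phenyl]propanal | O=CCCc1ccc(O[Si](C)(C)C(C)(C)C)cc1 | intermediate
4 | (R)-1-[4-(tert-butyldimethylsilyloxy)phenyl]hex-5-en-3-yl diisopinocampheylborinate | C=CC[C@@H](CCc1ccc(O[Si](C)(C)C(C)(C)C)cc1)OB([C@@H]1C[C@@H]2C[C@H]([C@H]1C)C2(C)C)[C@@H]1C[C@@H]2C[C@H]([C@H]1C)C2(C)C | intermediate (not isolated)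
5 | (R)-1-[4-(tert-butyldimethylsilyloxy)phenyl]hex-5-en-3-ol | C=CC[C@H](O)CCc1ccc(O[Si](C)(C)C(C)(C)C)cc1 | intermediate
6 | methyl (E)-3-(4-hydroxyphenyl)prop-2-enoate | COC(=O)/C=C/c1ccc(O)cc1 | starting material
7 | methyl (E)-3-[4-(tert-butyldimethylsilyloxy)phenyl]prop-2-enoate | COC(=O)/C=C/c1ccc(O[Si](C)(C)C(C)(C)C)cc1 | intermediate
8 | (E)-3-[4-(tert-butyldimethylsilyloxy)phenyl]prop-2-en-1-ol | OC/C=C/c1ccc(O[Si](C)(C)C(C)(C)C)cc1 | intermediate
9 | (E)-3-[4-(tert-butyldimethylsilyloxy)phenyl]prop-2-en-1-yl methyl carbonate | COC(=O)OC/C=C/c1ccc(O[Si](C)(C)C(C)(C)C)cc1 | intermediate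
10 | methyl acetoacetate | COC(=O)CC(C)=O | starting material
11 | methyl 2-[(1S)-1-[4-(tert-butyldimethylsilyloxy)phenyl]prop-2-en-1-yl]-3-oxobutanoate | COC(=O)C([C@H](C=C)c1ccc(O[Si](C)(C)C(C)(C)C)cc1)C(C)=O | intermediate
12 | methyl 2-[(1S,2E,5R)-1,7-bis[4-(tert-butyldimethylsilyloxy)phenyl]-5-hydroxyhept-2-en-1-yl]-3-oxobutanoate | COC(=O)C([C@H](/C=C/C[C@H](O)CCc1ccc(O[Si](C)(C)C(C)(C)C)cc1)c1ccc(O[Si](C)(C)C(C)(C)C)cc1)C(C)=O | intermediate
13 | chloroacetaldehyde dimethyl acetal | COC(CCl)OC | starting material
14 | N-methoxy-N-methylacetamide | CON(C)C(C)=O | starting material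
15 | lithium methoxyacetylide | [Li]C#COC | intermediate (not isolated)
16 | 4-methoxybut-3-yn-2-one | COC#CC(C)=O | intermediate
17 | methyl 2-[(1R,2E,5R)-1,7-bis[4-(tert-butyldimethylsilyloxy)phenyl]-5-(trimethylsilyloxy)hept-2-en-1-yl]-3-(trimethylsilyloxy)but-2-enoate | COC(=O)C([C@H](/C=C/C[C@H](O[Si](C)(C)C)CCc1ccc(O[Si](C)(C)C(C)(C)C)cc1)c1ccc(O[Si](C)(C)C(C)(C)C)cc1)=C(C)O[Si](C)(C)C | intermediate
18 | 2-[(1R,2E,5R)-1,7-bis[4-(tert-butyldimethylsilyloxy)phenyl]-5-(trimethylsilyloxy)hept-2-en-1-yl]-1-methoxy-1,3-bis(trimethylsilyloxy)buta-1,3-diene | COC(O[Si](C)(C)C)=C([C@H](/C=C/C[C@H](O[Si](C)(C)C)CCc1ccc(O[Si](C)(C)C(C)(C)C)cc1)c1ccc(O[Si](C)(C)C(C)(C)C)cc1)C(=C)O[Si](C)(C)C | intermediate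
19 | 1-[2,6-dimethoxy-5-[(1R,2E,5R)-1,7-bis[4-(tert-butyldimethylsilyloxy)phenyl]-5-(trimethylsilyloxy)hept-2-en-1-yl]-4,6-bis(trimethylsilyloxy)cyclohexa-1,4-dien-1-yl]ethan-1-one | CC(=O)C1=C(OC)CC(O[Si](C)(C)C)=C([C@H](/C=C/C[C@H](O[Si](C)(C)C)CCc2ccc(O[Si](C)(C)C(C)(C)C)cc2)c2ccc(O[Si](C)(C)C(C)(C)C)cc2)C1(OC)O[Si](C)(C)C | intermediate (not isolated)
20 | 1-[3-[(1R,2E,5R)-1,7-bis[4-(tert-butyldimethylsilyloxy)phenyl]-5-(trimethylsilyloxy)hept-2-en-1-yl]-2-hydroxy-6-methoxy-4-(trimethylsilyloxy)phenyl]ethan-1-one | CC(=O)c1c(OC)cc(O[Si](C)(C)C)c([C@H](/C=C/C[C@H](O[Si](C)(C)C)CCc2ccc(O[Si](C)(C)C(C)(C)C)cc2)c2ccc(O[Si](C)(C)C(C)(C)C)cc2)c1O | intermediate (not isolated)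
21 | 1-[3-[(1R,2E,5R)-1,7-bis[4-(tert-butyldimethylsilyloxy)phenyl]-5-hydroxyhept-2-en-1-yl]-2,4-dihydroxy-6-methoxyphenyl]ethan-1-one | CC(=O)c1c(OC)cc(O)c([C@H](/C=C/C[C@H](O)CCc2ccc(O[Si](C)(C)C(C)(C)C)cc2)c2ccc(O[Si](C)(C)C(C)(C)C)cc2)c1O | intermediate
22 | benzaldehyde | O=Cc1ccccc1 | starting material
23 | 1-[2,4-dihydroxy-3-[(1R,2E,5R)-5-hydroxy-1,7-bis(4-hydroxyphenyl)hept-2-en-1-yl]-6-methoxyphenyl]ethan-1-one | CC(=O)c1c(OC)cc(O)c([C@H](/C=C/C[C@H](O)CCc2ccc(O)cc2)c2ccc(O)cc2)c1O | intermediate (not isolated)
24 | (E)-1-[2,4-dihydroxy-3-[(1R,2E,5R)-5-hydroxy-1,7-bis(4-hydroxyphenyl)hept-2-en-1-yl]-6-methoxyphenyl]-3-phenylprop-2-en-1-one | COc1cc(O)c([C@H](/C=C/C[C@H](O)CCc2ccc(O)cc2)c2ccc(O)cc2)c(O)c1C(=O)/C=C/c1ccccc1 | target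

## Step count and least certain steps

Total: 13 steps. Longest linear sequence: 9 steps (steps 4, 5, 6, 7, 8, 10, 11, 12, 13, from 6).

**Step 12 (key step).** The donor-substituted alkyne of 16 is a weaker electrophile than a plain ynone, and the ketene acetal end of 18 is crowded by the C7 group. Cycloaddition may therefore be outrun by hydrolysis or desilylation of the diene, or by oligomerisation of the ynone. The reaction may also stall after the first C–C bond, or drift into the non-aromatisable closure through the central diene carbon. The fallback makes the same two ring bonds one at a time. It sets out from 18, which is condensed at its CH2 terminus with the ketene acetal 4,4-dimethoxybut-3-en-2-one (a reagent at the oxidation level of 16) under catalytic Me3SiOTf at −78 °C. Aqueous work-up should give the open-chain methyl 2-[(1S,2E,5R)-1,7-bis[4-(tert-butyldimethylsilyloxy)phenyl]-5-hydroxyhept-2-en-1-yl]-5-methoxy-3,7-dioxooct-5-enoate F1. A separate Claisen-type ring closure with LiN(SiMe3)2 in THF (the vinylogous ester carbon onto the ester carbonyl, with loss of methoxide) and aromatisation would bring the route back at 21.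

**Step 11.** LiN(iPr)2 may also remove the doubly activated C7 proton of the hindered, tetrasubstituted enol ether 17, which would erode the enantiomeric purity or move the C5=C6 bond. C-silylation and incomplete conversion are further risks, and the crude diene cannot be purified. The fallback avoids any lithium dienolate: it sets out from 12 and uses double soft enolisation with excess Me3SiOTf/Et3N in one flask, as known for 1,3-dicarbonyl compounds. The silyl-activated carbonyl is deprotonated by the amine at the exposed methyl only, and the route is rejoined at 18. No new compound is made on this way (F0).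

**Step 8.** Poor E/Z control, homodimerisation of 5 outpacing the cross reaction, or ruthenium hydride-induced migration of the terminal alkene of 11 into conjugation with ring C (which destroys C7) may lower the usefulness of the metathesis. The fallback forms C7 and the (E)-alkene together by conjugate addition and replaces steps 3 to 8. It sets out from 3 and 10 and comes back at 12.
- Asymmetric propargylation of 3 (allenylboronic acid pinacol ester, chiral phosphoric acid) would give (R)-1-[4-(tert-butyldimethylsilyloxy)phenyl]hex-5-yn-3-ol F2.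
- Syn-hydroboration with pinacolborane (Cp2Zr(H)Cl catalyst) would give the (E)-alkenylboronate (R,E)-1-[4-(tert-butyldimethylsilyloxy)phenyl]-6-(4,4,5,5-tetramethyl-1,3,2-dioxaborolan-2-yl)hex-5-en-3-ol F3.
- 4-Hydroxybenzaldehyde would be silylated to 4-(tert-butyldimethylsilyloxy)benzaldehyde F4 and condensed with 10 (piperidine/AcOH, Knoevenagel) to methyl 2-[4-(tert-butyldimethylsilyloxy)benzylidene]-3-oxobutanoate F5.
- Conjugate addition of F3 to F5 with [RhCl(C2H4)2]2 and a chiral bicyclo[2.2.2]octadiene ligand (catalytic KOH, dioxane/water) would deliver 12.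

**Step 13.** In concentrated hydroxide the acetophenone is a polyphenoxide whose para-oxido group makes the acetyl group a vinylogous carboxylate. Enolisation may therefore be slow while benzaldehyde is consumed by disproportionation. The electron-rich polyanion may also oxidise in air, and the chalcone may close to the flavanone on acidification. The fallback masks the para hydroxyl before the condensation. It sets out from 21 and comes back at 24.
- Selective alkylation of the non-chelated hydroxyl (allyl bromide, K2CO3, acetone) would give 1-[4-(allyloxy)-3-[(1R,2E,5R)-1,7-bis[4-(tert-butyldimethylsilyloxy)phenyl]-5-hydroxyhept-2-en-1-yl]-2-hydroxy-6-methoxyphenyl]ethan-1-one F6.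
- Claisen–Schmidt condensation with 22 (KOH, EtOH, which also removes the aryl silyl ethers) would give the 4'-O-allyl ether of the target, F7.
- Deallylation with zerovalent palladium (Pd(PPh3)4, morpholine, THF) would give 24.

## Further compounds

F1 | step 12 | methyl 2-[(1S,2E,5R)-1,7-bis[4-(tert-butyldimethylsilyloxy)phenyl]-5-hydroxyhept-2-en-1-yl]-5-methoxy-3,7-dioxooct-5-enoate | COC(=O)C([C@H](/C=C/C[C@H](O)CCc1ccc(O[Si](C)(C)C(C)(C)C)cc1)c1ccc(O[Si](C)(C)C(C)(C)C)cc1)C(=O)CC(OC)=CC(C)=O
F0 | step 11 | none | none
F2 | step 8 | (R)-1-[4-(tert-butyldimethylsilyloxy)phenyl]hex-5-yn-3-ol | C#CC[C@H](O)CCc1ccc(O[Si](C)(C)C(C)(C)C)cc1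
F3 | step 8 | (R,E)-1-[4-(tert-butyldimethylsilyloxy)phenyl]-6-(4,4,5,5-tetramethyl-1,3,2-dioxaborolan-2-yl)hex-5-en-3-ol | CC1(C)OB(/C=C/C[C@H](O)CCc2ccc(O[Si](C)(C)C(C)(C)C)cc2)OC1(C)C
F4 | step 8 | 4-(tert-butyldimethylsilyloxy)benzaldehyde | O=Cc1ccc(O[Si](C)(C)C(C)(C)C)cc1
F5 | step 8 | methyl 2-[4-(tert-butyldimethylsilyloxy)benzylidene]-3-oxobutanoate | COC(=O)C(=Cc1ccc(O[Si](C)(C)C(C)(C)C)cc1)C(C)=O
F6 | step 13 | 1-[4-(allyloxy)-3-[(1R,2E,5R)-1,7-bis[4-(tert-butyldimethylsilyloxy)phenyl]-5-hydroxyhept-2-en-1-yl]-2-hydroxy-6-methoxyphenyl]ethan-1-one | CC(=O)c1c(OC)cc(OCC=C)c([C@H](/C=C/C[C@H](O)CCc2ccc(O[Si](C)(C)C(C)(C)C)cc2)c2ccc(O[Si](C)(C)C(C)(C)C)cc2)c1O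
F7 | step 13 | (E)-1-[4-(allyloxy)-2-hydroxy-3-[(1R,2E,5R)-5-hydroxy-1,7-bis(4-hydroxyphenyl)hept-2-en-1-yl]-6-methoxyphenyl]-3-phenylprop-2-en-1-one | COc1cc(OCC=C)c([C@H](/C=C/C[C@H](O)CCc2ccc(O)cc2)c2ccc(O)cc2)c(O)c1C(=O)/C=C/c1ccccc1
A1 | alternative 1 | 6-[(2R,3E,6R)-6-(tert-butyldimethylsilyloxy)-2,8-bis[4-(methoxymethoxy)phenyl]oct-3-en-1-yl]-4-methoxy-2H-pyran-2-one | COC1=CC(=O)OC(C[C@H](/C=C/C[C@H](O[Si](C)(C)C(C)(C)C)CCc2ccc(OCOC)cc2)c2ccc(OCOC)cc2)=C1
A2 | alternative 1 | 2-[(1R,2E,5R)-5-(tert-butyldimethylsilyloxy)-1,7-bis[4-(methoxymethoxy)phenyl]hept-2-en-1-yl]-5-methoxybenzene-1,3-diol | COc1cc(O)c([C@H](/C=C/C[C@H](O[Si](C)(C)C(C)(C)C)CCc2ccc(OCOC)cc2)c2ccc(OCOC)cc2)c(O)c1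
A3 | alternative 2 | 4-[(1S,2E,5R)-5-(tert-butyldimethylsilyloxy)-1,7-bis[4-(tert-butyldimethylsilyloxy)phenyl]hept-2-en-1-yl]-3-(triisopropylsilyloxy)cyclobut-2-en-1-one | O=C1C=C(O[Si](C(C)C)(C(C)C)C(C)C)C1[C@H](/C=C/C[C@H](O[Si](C)(C)C(C)(C)C)CCc1ccc(O[Si](C)(C)C(C)(C)C)cc1)c1ccc(O[Si](C)(C)C(C)(C)C)cc1
A4 | alternative 2 | methoxyacetylene | COC#C
A5 | alternative 2 | 2-[(1R,2E,5R)-5-(tert-butyldimethylsilyloxy)-1,7-bis[4-(tert-butyldimethylsilyloxy)phenyl]hept-2-en-1-yl]-5-methoxy-3-(triisopropylsilyloxy)phenol | COc1cc(O)c([C@H](/C=C/C[C@H](O[Si](C)(C)C(C)(C)C)CCc2ccc(O[Si](C)(C)C(C)(C)C)cc2)c2ccc(O[Si](C)(C)C(C)(C)C)cc2)c(O[Si](C(C)C)(C(C)C)C(C)C)c1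
A6 | alternative 3 | 3-[(1R,2E,5R)-5-(tert-butyldimethylsilyloxy)-1,7-bis[4-(methoxymethoxy)phenyl]hept-2-en-1-yl]-4-hydroxy-6-(2-oxopropyl)-2H-pyran-2-one | CC(=O)CC1=CC(O)=C([C@H](/C=C/C[C@H](O[Si](C)(C)C(C)(C)C)CCc2ccc(OCOC)cc2)c2ccc(OCOC)cc2)C(=O)O1
A7 | alternative 3 | 1-[3-[(1R,2E,5R)-5-(tert-butyldimethylsilyloxy)-1,7-bis[4-(methoxymethoxy)phenyl]hept-2-en-1-yl]-2,4,6-trihydroxyphenyl]ethan-1-one | CC(=O)c1c(O)cc(O)c([C@H](/C=C/C[C@H](O[Si](C)(C)C(C)(C)C)CCc2ccc(OCOC)cc2)c2ccc(OCOC)cc2)c1O
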